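**Assumption:** I read the SMILES as (+)-lariciresinol (7S,8R,8'R; 7,8-trans, 8,8'-cis) carrying a threo-(7''R,8''R)-guaiacylglycerol unit on O-4'. Locants: C7–C9 = tetrahydrofuran aryl unit, C7'–C9' = benzyl unit, C7''–C9'' = glycerol unit.

## Retrosynthetic overview
1. The last steps only unmask (two aryl allyl ethers, one TBS ether, reductive loss of an oxazolidinone). The threo C7''–C8'' bond is cut by an Evans boron syn-aldol between the aryloxyacetyl imide of the whole lariciresinol half and O-allylvanillin.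
2. The imide goes back by O-alkylation with a bromoacetate to 4-O-allyl-(+)-lariciresinol, whose 4'-phenol is carried as a TIPS ether.
3. The tetrahydrofuran (second ring made, the one that is kept) comes from cationic C7–O closure of a triol. The triol's C7–C8 bond comes from a lithium-enolate aldol of an (R)-β-arylmethyl-γ-butyrolactone with the same O-allylvanillin.
4. The butyrolactone (first ring made, later opened by hydride) comes from Evans alkylation of the dihydroferuloyl imide with tert-butyl bromoacetate, which sets C8'.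
5. Starting materials: ferulic acid, vanillin, (S)-4-benzyloxazolidin-2-one, tert-butyl bromoacetate, ethyl bromoacetate.

## Route

**Step 1**
Reactants: 1 (E)-ferulic acid
Product: 2 dihydroferulic acid
Conditions: H2 (1 atm), Pd/C (10 wt %), MeOH, rt
Reagents that add atoms: none
Why: Catalytic hydrogenation saturates only the cinnamic C=C, while the arene, acid and phenol are inert at 1 atm.

**Step 2**
Reactants: 2 dihydroferulic acid
Product: 4 3-[3-methoxy-4-(triisopropylsilyloxy)phenyl]propanoic acid, via bis-TIPS silyl ester 3 (not isolated)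
Conditions: TIPSCl (2.3 equiv), imidazole, DMF, rt; then K2CO3, THF/MeOH/H2O, rt; 1 M HCl to pH 3
Reagents that add atoms: triisopropylsilyl chloride, CC(C)[Si](Cl)(C(C)C)C(C)C
Why: Silylation caps both the phenol and the acid, and mild basic hydrolysis then cleaves only the much more labile silyl ester, leaving a bulky aryl silyl ether that tolerates the later enolate, hydride and acid steps.

**Step 3**
Reactants: 4 TIPS-protected acid; 5 (S)-4-benzyl-1,3-oxazolidin-2-one
Product: 7 (4S)-4-benzyl-3-{3-[3-methoxy-4-(triisopropylsilyloxy)phenyl]propanoyl}-1,3-oxazolidin-2-one, via mixed pivalic anhydride 6 (not isolated)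
Conditions: PivCl, Et3N, THF, −20 °C; then LiCl, 5, −20 °C to rt
Reagents that add atoms: pivaloyl chloride, CC(C)(C)C(=O)Cl (its acyl group stays only in intermediate 6, nothing of it in 7)
Why: This is N-acylation of the auxiliary through a mixed anhydride, where the hindered pivaloyl carbonyl steers the LiCl-activated oxazolidinone to the arylpropanoyl carbonyl.

**Step 4**
Reactants: 7 N-acyl oxazolidinone; 8 tert-butyl bromoacetate
Product: 10 tert-butyl (3R)-4-[(4S)-4-benzyl-2-oxo-1,3-oxazolidin-3-yl]-3-[3-methoxy-4-(triisopropylsilyloxy)benzyl]-4-oxobutanoate, via sodium Z-enolate 9 (not isolated)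
Conditions: NaN(SiMe3)2, THF, −78 °C; then 8, −78 to −40 °C
Reagents that add atoms: NaN(SiMe3)2, [Na+].C[Si](C)(C)[N-][Si](C)(C)C (its sodium stays only in intermediate 9, nothing of it in 10)
Why: In this Evans asymmetric alkylation the chelated Z-enolate is shielded on one face by the 4-benzyl group, so the bromoacetate enters from the other face and sets C8' as R (dr usually >95:5, minor isomer removed on silica).

**Step 5**
Reactants: 10 alkylated imide
Product: 11 tert-butyl (3R)-4-hydroxy-3-[3-methoxy-4-(triisopropylsilyloxy)benzyl]butanoate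
Conditions: LiBH4, MeOH (1.5 equiv), THF, 0 °C
Reagents that add atoms: none
Why: Borohydride reduces the activated exocyclic imide carbonyl chemoselectively to CH2OH, the hindered tert-butyl ester survives, and C8' is untouched.

**Step 6**
Reactants: 11 hydroxy ester
Product: 12 (4R)-4-[3-methoxy-4-(triisopropylsilyloxy)benzyl]dihydrofuran-2(3H)-one
Conditions: p-TsOH·H2O (10 mol %), toluene, 60 °C
Reagents that add atoms: none
Why: Acid-catalysed lactonisation (intramolecular transesterification) of a γ-hydroxy ester is strongly favoured, and the aryl TIPS ether is stable to catalytic sulfonic acid.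

**Step 7**
Reactants: 13 vanillin
Product: 14 4-(allyloxy)-3-methoxybenzaldehyde (O-allylvanillin)
Conditions: allyl bromide, K2CO3, DMF, rt
Reagents that add atoms: allyl bromide, C=CCBr
Why: This Williamson ether synthesis on an acidic phenol gives the aldehyde partner for both aldol reactions.

**Step 8**
Reactants: 12 (R)-lactone; 14 O-allylvanillin
Product: 16 (3S,4R)-3-{[4-(allyloxy)-3-methoxyphenyl](hydroxy)methyl}-4-[3-methoxy-4-(triisopropylsilyloxy)benzyl]dihydrofuran-2(3H)-one (both C7 carbinol epimers), via lithium lactone enolate 15 (not isolated)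
Conditions: LiN(SiMe3)2, THF, −78 °C; then 14, −78 °C; AcOH quench at −78 °C
Reagents that add atoms: LiN(SiMe3)2, [Li+].C[Si](C)(C)[N-][Si](C)(C)C (its lithium stays only in intermediate 15, nothing of it in 16)
Why: In this intermolecular lithium-enolate aldol addition the aldehyde approaches anti to the C8' arylmethyl group, which sets C8 trans to it, and the C7 carbinol mixture does not matter because step 10 erases it.

**Step 9**
Reactants: 16 aldol lactone
Product: 17 (2R,3R)-2-{[4-(allyloxy)-3-methoxyphenyl](hydroxy)methyl}-3-[3-methoxy-4-(triisopropylsilyloxy)benzyl]butane-1,4-diol (both C7 epimers)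
Conditions: LiAlH4, THF, 0 °C to rt; H2O / 15% aq NaOH / H2O work-up
Reagents that add atoms: none
Why: Hydride reduction of the lactone to the 1,4-diol outruns retro-aldol at 0 °C and touches neither C8 nor C8', and the allyl and TIPS aryl ethers are inert.

**Step 10**
Reactants: 17 triol
Product: 19 {(2S,3R,4R)-2-[4-(allyloxy)-3-methoxyphenyl]-4-[3-methoxy-4-(triisopropylsilyloxy)benzyl]tetrahydrofuran-3-yl}methanol (4-O-allyl-4'-O-TIPS-(+)-lariciresinol), via benzylic cation 18 (not isolated)
Conditions: 10-camphorsulfonic acid (10 mol %), CH2Cl2 (0.02 M), 0 °C, stopped with Et3N at full conversion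
Reagents that add atoms: none
Why: In this SN1 cyclodehydration both carbinol epimers ionise to one p-alkoxybenzylic cation, and C9'-OH closes the five-membered ring reversibly (C9-OH could only give an oxetane), so the aryl group settles trans to the C8 hydroxymethyl instead of all-cis and C7 is set as S.

**Step 11**
Reactants: 19 TIPS ether
Product: 20 4-O-allyl-(+)-lariciresinol (free 4'-phenol, free C9-OH)
Conditions: Bu4NF, THF, 0 °C
Reagents that add atoms: none
Why: Fluoride-driven desilylation of the aryl silyl ether is fast and leaves the allyl ether, the tetrahydrofuran and the alcohol alone.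

**Step 12**
Reactants: 20 phenol; 21 ethyl bromoacetate
Product: 22 ethyl 2-{4-[((3R,4R,5S)-5-[4-(allyloxy)-3-methoxyphenyl]-4-(hydroxymethyl)tetrahydrofuran-3-yl)methyl]-2-methoxyphenoxy}acetate
Conditions: K2CO3, acetone, reflux
Reagents that add atoms: none
Why: In this Williamson etherification carbonate deprotonates only the phenol, so the primary alcohol is not alkylated.

**Step 13**
Reactants: 22 hydroxy ester
Product: 23 C9-O-TBS ether of 22
Conditions: TBSCl, imidazole, CH2Cl2, rt
Reagents that add atoms: tert-butyldimethylsilyl chloride, CC(C)(C)[Si](C)(C)Cl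
Why: Silyl ether formation removes the only protic group that would consume the boron triflate in step 16.

**Step 14**
Reactants: 23 ethyl ester
Product: 24 aryloxyacetic acid (C9-O-TBS, 4-O-allyl)
Conditions: LiOH·H2O, THF/H2O, 0 °C to rt; cold 0.5 M HCl to pH 4
Reagents that add atoms: LiOH, [Li+].[OH-] (its oxygen ends in the carboxyl group)
Why: Saponification of an activated aryloxyacetate is fast at 0 °C, and no stereocentre is acidic.

**Step 15**
Reactants: 24 acid; 5 (S)-4-benzyl-1,3-oxazolidin-2-one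
Product: 26 (4S)-4-benzyl-3-(aryloxyacetyl)-1,3-oxazolidin-2-one of the lariciresinol half, via mixed pivalic anhydride 25 (not isolated)
Conditions: PivCl, Et3N, THF, −20 °C; then LiCl, 5, −20 °C to rt
Reagents that add atoms: pivaloyl chloride, CC(C)(C)C(=O)Cl (its acyl group stays only in intermediate 25, nothing of it in 26)
Why: This is the same mixed-anhydride N-acylation as step 3, with attack at the unhindered aryloxyacetyl carbonyl.

**Step 16**
Reactants: 26 aryloxyacetyl imide; 14 O-allylvanillin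
Product: 28 (4S)-4-benzyl-3-[(2S,3R)-3-[4-(allyloxy)-3-methoxyphenyl]-2-(aryloxy)-3-hydroxypropanoyl]-1,3-oxazolidin-2-one (syn aldol), via dibutylboron Z-enolate 27 (not isolated)
Conditions: n-Bu2BOTf, Et3N, CH2Cl2, −78 to 0 °C; 14, −78 to 0 °C; pH 7 phosphate buffer, MeOH, 30% H2O2, 0 °C
Reagents that add atoms: n-Bu2BOTf, CCCCB(CCCC)OS(=O)(=O)C(F)(F)F (its Bu2B group stays only in intermediate 27, nothing of it in 28)
Why: In this Evans syn-aldol the Z-boron enolate reacts through a closed Zimmerman–Traxler chair with the auxiliary carbonyl dipole opposed, so the (S)-benzyl group fixes the enolate face and sets C8'' and C7'' together in the syn (threo) sense that becomes 7''R,8''R.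

**Step 17**
Reactants: 28 aldol adduct
Product: 29 (1R,2R)-1-[4-(allyloxy)-3-methoxyphenyl]-2-(aryloxy)propane-1,3-diol (C9-O-TBS, 4-O-allyl lariciresinol as the aryl part)
Conditions: NaBH4, THF/H2O (4:1), 0 °C to rt
Reagents that add atoms: none
Why: Borohydride reductively cleaves the imide to the primary alcohol under nearly neutral conditions, which avoids retro-aldol and C8'' epimerisation and returns the auxiliary.

**Step 18**
Reactants: 29 TBS ether
Product: 30 bis(O-allyl) ether of the target (three free alcohols)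
Conditions: Bu4NF, THF, 0 °C to rt
Reagents that add atoms: none
Why: Fluoride desilylation is done while both phenols are still capped, so basic fluoride cannot generate a quinone methide from the benzylic alcohol.

**Step 19**
Reactants: 30 bis(allyl) ether
Product: 31 target CNP0158473.2
Conditions: Pd(PPh3)4 (10 mol %), morpholine (10 equiv), degassed THF, rt
Reagents that add atoms: none
Why: In this Tsuji–Trost deallylation zerovalent palladium ionises the aryl allyl ethers to π-allyl complexes that morpholine captures, and because the conditions are neither acidic nor reductive the benzylic C7–O and C7''–OH bonds and all five stereocentres are preserved.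

## Compound list
1 | (E)-ferulic acid | COc1cc(/C=C/C(=O)O)ccc1O | starting material
2 | dihydroferulic acid | COc1cc(CCC(=O)O)ccc1O | intermediate
3 | triisopropylsilyl 3-[3-methoxy-4-(triisopropylsilyloxy)phenyl]propanoate | COc1cc(CCC(=O)O[Si](C(C)C)(C(C)C)C(C)C)ccc1O[Si](C(C)C)(C(C)C)C(C)C | intermediate
4 | 3-[3-methoxy-4-(triisopropylsilyloxy)phenyl]propanoic acid | COc1cc(CCC(=O)O)ccc1O[Si](C(C)C)(C(C)C)C(C)C | intermediate
5 | (S)-4-benzyl-1,3-oxazolidin-2-one | O=C1N[C@@H](Cc2ccccc2)CO1 | starting material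
6 | mixed pivalic anhydride of acid 4 | COc1cc(CCC(=O)OC(=O)C(C)(C)C)ccc1O[Si](C(C)C)(C(C)C)C(C)C | intermediate
7 | (4S)-4-benzyl-3-{3-[3-methoxy-4-(triisopropylsilyloxy)phenyl]propanoyl}-1,3-oxazolidin-2-one | COc1cc(CCC(=O)N2[C@@H](Cc3ccccc3)COC2=O)ccc1O[Si](C(C)C)(C(C)C)C(C)C | intermediate
8 | tert-butyl bromoacetate | CC(C)(C)OC(=O)CBr | starting material
9 | sodium (Z)-enolate of 7 | [Na+].[O-]/C(=C\Cc1ccc(O[Si](C(C)C)(C(C)C)C(C)C)c(OC)c1)N1[C@@H](Cc2ccccc2)COC1=O | intermediate
10 | tert-butyl (3R)-4-[(4S)-4-benzyl-2-oxo-1,3-oxazolidin-3-yl]-3-[3-methoxy-4-(triisopropylsilyloxy)benzyl]-4-oxobutanoate | COc1cc(C[C@H](CC(=O)OC(C)(C)C)C(=O)N2[C@@H](Cc3ccccc3)COC2=O)ccc1O[Si](C(C)C)(C(C)C)C(C)C | intermediate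
11 | tert-butyl (3R)-4-hydroxy-3-[3-methoxy-4-(triisopropylsilyloxy)benzyl]butanoate | COc1cc(C[C@H](CC(=O)OC(C)(C)C)CO)ccc1O[Si](C(C)C)(C(C)C)C(C)C | intermediate
12 | (4R)-4-[3-methoxy-4-(triisopropylsilyloxy)benzyl]dihydrofuran-2(3H)-one | COc1cc(C[C@H]2COC(=O)C2)ccc1O[Si](C(C)C)(C(C)C)C(C)C | intermediate
13 | vanillin | COc1cc(C=O)ccc1O | starting material
14 | 4-(allyloxy)-3-methoxybenzaldehyde | C=CCOc1ccc(C=O)cc1OC | intermediate
15 | lithium enolate of lactone 12 | [Li+].COc1cc(C[C@H]2COC([O-])=C2)ccc1O[Si](C(C)C)(C(C)C)C(C)C | intermediate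
16 | (3S,4R)-aldol lactone, both C7 carbinol epimers | COc1cc(C[C@H]2COC(=O)[C@@H]2C(O)c3ccc(OCC=C)c(OC)c3)ccc1O[Si](C(C)C)(C(C)C)C(C)C | intermediate
17 | (2R,3R)-triol, both C7 epimers | COc1cc(C[C@@H](CO)[C@H](CO)C(O)c2ccc(OCC=C)c(OC)c2)ccc1O[Si](C(C)C)(C(C)C)C(C)C | intermediate
18 | C7 benzylic cation from 17 | COc1cc(C[C@@H](CO)[C@H](CO)[CH+]c2ccc(OCC=C)c(OC)c2)ccc1O[Si](C(C)C)(C(C)C)C(C)C | intermediate
19 | 4-O-allyl-4'-O-TIPS-(+)-lariciresinol (7S,8R,8'R) | COc1cc(C[C@H]2CO[C@H](c3ccc(OCC=C)c(OC)c3)[C@H]2CO)ccc1O[Si](C(C)C)(C(C)C)C(C)C | intermediate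
20 | 4-O-allyl-(+)-lariciresinol | COc1cc(C[C@H]2CO[C@H](c3ccc(OCC=C)c(OC)c3)[C@H]2CO)ccc1O | intermediate
21 | ethyl bromoacetate | CCOC(=O)CBr | starting material
22 | ethyl (4'-O-lariciresinyl)acetate, 4-O-allyl, C9-OH free | CCOC(=O)COc1ccc(C[C@H]2CO[C@H](c3ccc(OCC=C)c(OC)c3)[C@H]2CO)cc1OC | intermediate
23 | C9-O-TBS ether of 22 | CCOC(=O)COc1ccc(C[C@H]2CO[C@H](c3ccc(OCC=C)c(OC)c3)[C@H]2CO[Si](C)(C)C(C)(C)C)cc1OC | intermediate
24 | aryloxyacetic acid from 23 | OC(=O)COc1ccc(C[C@H]2CO[C@H](c3ccc(OCC=C)c(OC)c3)[C@H]2CO[Si](C)(C)C(C)(C)C)cc1OC | intermediate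
25 | mixed pivalic anhydride of acid 24 | CC(C)(C)C(=O)OC(=O)COc1ccc(C[C@H]2CO[C@H](c3ccc(OCC=C)c(OC)c3)[C@H]2CO[Si](C)(C)C(C)(C)C)cc1OC | intermediate
26 | (4S)-4-benzyl-3-(aryloxyacetyl)oxazolidin-2-one | O=C(COc1ccc(C[C@H]2CO[C@H](c3ccc(OCC=C)c(OC)c3)[C@H]2CO[Si](C)(C)C(C)(C)C)cc1OC)N1[C@@H](Cc2ccccc2)COC1=O | intermediate
27 | dibutylboron (Z)-enolate of 26 | CCCCB(CCCC)O/C(=C\Oc1ccc(C[C@H]2CO[C@H](c3ccc(OCC=C)c(OC)c3)[C@H]2CO[Si](C)(C)C(C)(C)C)cc1OC)N1[C@@H](Cc2ccccc2)COC1=O | intermediate
28 | (2S,3R)-syn aldol imide | COc1cc([C@@H](O)[C@@H](C(=O)N2[C@@H](Cc3ccccc3)COC2=O)Oc2ccc(C[C@H]3CO[C@H](c4ccc(OCC=C)c(OC)c4)[C@H]3CO[Si](C)(C)C(C)(C)C)cc2OC)ccc1OCC=C | intermediate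
29 | (7''R,8''R)-diol, C9-O-TBS, bis(O-allyl) | COc1cc([C@@H](O)[C@@H](CO)Oc2ccc(C[C@H]3CO[C@H](c4ccc(OCC=C)c(OC)c4)[C@H]3CO[Si](C)(C)C(C)(C)C)cc2OC)ccc1OCC=C | intermediate
30 | bis(O-allyl) ether of the target | COc1cc([C@@H](O)[C@@H](CO)Oc2ccc(C[C@H]3CO[C@H](c4ccc(OCC=C)c(OC)c4)[C@H]3CO)cc2OC)ccc1OCC=C | intermediate
31 | CNP0158473.2, (+)-lariciresinol 4'-O-[threo-(7''R,8''R)-guaiacylglycer-8''-yl] ether | COc1cc([C@@H](O)[C@@H](CO)Oc2ccc(C[C@H]3CO[C@H](c4ccc(O)c(OC)c4)[C@H]3CO)cc2OC)ccc1O | target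

## Counts and risks
- Total step count: 19.
- Longest linear sequence: 18 (steps 1–6 and 8–19). Step 7 is a one-step side branch.

**Step 10 (cationic ring closure).**
- The risks are re-ionisation of the product, with Friedel–Crafts closure onto the pendant arene to give an aryltetralin, and incomplete 7,8-trans selectivity.
- The fallback sets out from 17 and comes back at 19. It replaces the acid-generated cation with a quinone methide formed without acid.
- The allyl ether of 17 is removed first with Pd(PPh3)4 and morpholine in THF to give the free-phenol triol F1.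
- Me3SiBr in CH2Cl2 at 0 °C converts only the p-hydroxybenzylic alcohol into the benzylic bromide F2.
- Shaking with saturated aqueous NaHCO3 eliminates HBr to the p-quinone methide F3. C9'-OH adds to it at once in an intramolecular 1,6-oxa-addition, anti to the C8 hydroxymethyl group, to give 4'-O-TIPS-(+)-lariciresinol F4.
- Re-allylation of the free phenol (allyl bromide, K2CO3, acetone) gives 19.

**Step 16 (late boron aldol on a polyether substrate).**
- The risks are sequestration of n-Bu2BOTf by the many ether oxygens, Lewis-acid opening of the 2-aryltetrahydrofuran, and low conversion with the electron-rich aldehyde.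
- The fallback sets out from 23 (with 14) and comes back at 29. It keeps an aldol C–C bond formation but moves stereocontrol to a catalyst.
- The lithium enolate of 23 (LiN(SiMe3)2, THF, −78 °C) adds to 14 to give the stereorandom hydroxy ester F5.
- Dess–Martin periodinane oxidises F5 to the α-aryloxy β-keto ester F6, whose C8'' epimerises freely.
- Asymmetric transfer hydrogenation with dynamic kinetic resolution follows (RuCl(p-cymene)[(S,S)-TsDPEN], HCO2H/Et3N, CH2Cl2, 30 °C). The (S,S) catalyst should deliver 7''R by the usual aryl ketone model, and this sense has to be confirmed on the first run. The product is the syn (2S,3R)-hydroxy ester F7.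
- LiBH4 in THF reduces the ester of F7 to 29.

**Step 17 (auxiliary removal from a free β-hydroxy imide).**
- The risks are retro-aldol, C8'' epimerisation and endocyclic opening of the oxazolidinone.
- The fallback sets out from 28 and comes back at 30.
- The carbinol is first silylated (TBSOTf, 2,6-lutidine, CH2Cl2, −78 °C) to the C7''-O-TBS imide F8, which can no longer undergo retro-aldol.
- LiBH4 with MeOH in THF at 0 °C gives the bis-TBS primary alcohol F9.
- Excess Bu4NF removes both silyl groups in one operation to give 30. Any silyl migration between O7'' and O9'' is therefore harmless.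

## Further compounds
F1 | step 10 | free-phenol triol (2R,3R; both C7 epimers; 4'-O-TIPS) | COc1cc(C[C@@H](CO)[C@H](CO)C(O)c2ccc(O)c(OC)c2)ccc1O[Si](C(C)C)(C(C)C)C(C)C
F2 | step 10 | C7 benzylic bromide of F1 | COc1cc(C[C@@H](CO)[C@H](CO)C(Br)c2ccc(O)c(OC)c2)ccc1O[Si](C(C)C)(C(C)C)C(C)C
F3 | step 10 | p-quinone methide from F2 | COc1cc(C[C@@H](CO)[C@H](CO)C=C2C=CC(=O)C(OC)=C2)ccc1O[Si](C(C)C)(C(C)C)C(C)C
F4 | step 10 | 4'-O-TIPS-(+)-lariciresinol | COc1cc(C[C@H]2CO[C@H](c3ccc(O)c(OC)c3)[C@H]2CO)ccc1O[Si](C(C)C)(C(C)C)C(C)C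
F5 | step 16 | ethyl 2-aryloxy-3-hydroxy-3-arylpropanoate, all C7''/C8'' isomers | CCOC(=O)C(Oc1ccc(C[C@H]2CO[C@H](c3ccc(OCC=C)c(OC)c3)[C@H]2CO[Si](C)(C)C(C)(C)C)cc1OC)C(O)c1ccc(OCC=C)c(OC)c1
F6 | step 16 | ethyl 2-aryloxy-3-oxo-3-arylpropanoate, C8'' labile | CCOC(=O)C(Oc1ccc(C[C@H]2CO[C@H](c3ccc(OCC=C)c(OC)c3)[C@H]2CO[Si](C)(C)C(C)(C)C)cc1OC)C(=O)c1ccc(OCC=C)c(OC)c1
F7 | step 16 | ethyl (2S,3R)-syn-2-aryloxy-3-hydroxy-3-arylpropanoate | COc1cc([C@@H](O)[C@@H](C(=O)OCC)Oc2ccc(C[C@H]3CO[C@H](c4ccc(OCC=C)c(OC)c4)[C@H]3CO[Si](C)(C)C(C)(C)C)cc2OC)ccc1OCC=C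
F8 | step 17 | C7''-O-TBS ether of imide 28 | COc1cc([C@@H](O[Si](C)(C)C(C)(C)C)[C@@H](C(=O)N2[C@@H](Cc3ccccc3)COC2=O)Oc2ccc(C[C@H]3CO[C@H](c4ccc(OCC=C)c(OC)c4)[C@H]3CO[Si](C)(C)C(C)(C)C)cc2OC)ccc1OCC=C
F9 | step 17 | C7'',C9-bis-O-TBS primary alcohol | COc1cc([C@@H](O[Si](C)(C)C(C)(C)C)[C@@H](CO)Oc2ccc(C[C@H]3CO[C@H](c4ccc(OCC=C)c(OC)c4)[C@H]3CO[Si](C)(C)C(C)(C)C)cc2OC)ccc1OCC=C
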